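Target in the north-west run levels at a mean of 70.4 % of the charge from 50.0 s on. That is 9.60 % of the charge below the 0.80 equiv of coupling partner, your limiting reagent if each target costs one partner.

| setting | north-west | north | alpha | gamma | theta |
|---|---|---|---|---|---|
| starting material | 0.17 M | 0.085 M | 0.17 M | 0.17 M (fed, over 1.5 min) | 0.17 M |
| coupling partner | 0.80 equiv | 0.80 equiv | 0.800 equiv | 0.800 equiv | 0.800 equiv (fed, over 1.5 min) |
| remark | run made earlier | run made earlier | everything together at the start | all else is in the flask from the start; the feed brings no volume worth counting | all else is in the flask from the start; the feed brings no volume worth counting |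
| time |  |  | 2.0 min | 2.0 min | 2.0 min |

| run | time / s | target / % | starting material / % |
|---|---|---|---|
| north-west | 15.0 | 37 | 0 |
| north-west | 30.0 | 66 | 2 |
| north-west | 50.0 | 73 | 3 |
| north-west | 60.0 | 71 | 0 |
| north-west | 80.0 | 72 | 0 |
| north-west | 90.0 | 65 | 2 |
| north-west | 120 | 71 | 0 |
| north | 10.0 | 20 | 1 |
| north | 15.0 | 35 | 0 |
| north | 20.0 | 53 | 0 |
| north | 25.0 | 55 | 1 |

(standard deviation of a reading: 2 percentage points)



1. the flask with the highest amount of target, in percent of the starting material charged ("all alike" if they lie within 1.5 percentage points) (alpha / gamma / theta / all alike)
2. final target, as a percentage of the starting material charged, in alpha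
3. final target, as a percentage of the starting material charged, in gamma
4. final target, as a percentage of the starting material charged, in theta

Climb the ladder of times. On the fastest rung, starting material reads 0 % at 15.0 s while target reads 37 %, so most of the charge already sits in unseen forms. The next rung is the target clock, the level divided by the early slope: 28.5 s. The north run, at half the concentration, reads 35 % at 15.0 s, within scatter of north-west, so the clock does not follow concentration. Its last reading, at 25.0 s, comes before one clock is over, so you cannot take it as an end value. Above that stands the feed, 1.5 min, and here you count turnovers: the clock count, feed time over clock, is 3.15. The top rung, 2.0 min, leaves 1.05 clocks after the feed, so both fed flasks have time to finish.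

My own bet charges the gap to partner waiting in the flask, at 9.60 % per clock. Alpha repeats north-west, so it lands near 70.4 %. For gamma I assume the partner lasts through the feed and count all 3.15 clocks as waiting, so my estimate of target is about 49.7 %, less than alpha. In theta the partner enters a stock of unseen forms and waits less than a clock, so target nears 0.80 of the charge, putting theta first.

The forecast differs, with gamma highest at 76 %, theta at 55 % and alpha at 72 %, on the ground that “the intermediate is lost when partner is scarce”.

Theta gives 78.9 %, alpha 70.7 % and gamma 54.9 %, so theta stands highest.

    starting material → intermediate A (k = 2.50 s⁻¹)
    coupling partner + intermediate A → side product (k = 0.170 M⁻¹ s⁻¹)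
    intermediate A → intermediate B (k = 0.170 s⁻¹)
    coupling partner + intermediate B → intermediate C (k = 13.0 M⁻¹ s⁻¹)
    intermediate C → target (k = 0.0860 s⁻¹)
    2 coupling partner → self-condensation product (k = 0.0550 M⁻¹ s⁻¹)

Gamma ends with 21.7 % of the charge, counted as partner, in self-condensation product, against 0.0138 % in theta. Your 3.15 clocks at 9.60 % each put gamma at 49.7 %, 5.2 percentage points under the result, and coupling partner in gamma reads 5.84 % of its own charge at 1.00 min and 0 % at 1.50 min, so it did not wait through all of that count. The same count gives 49.7 % again for the neighbour of gamma at 0.68 M of starting material, and that flask ends at 33.3 %.

The readings are calculated with made-up constants, noise included.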